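## Structural features

The target is a 3,5-dihydro-1-benzofuran-6(2H)-one. Ring A (O1, C2, C3, C3a, C7a, a dihydrofuran) is fused along C3a–C7a to ring B (C3a, C4, C5, C6, C7, C7a), and ring C, a 3,4,5-trimethoxyphenyl group, sits on C2. Ring B is a linearly conjugated cyclohexa-2,4-dienone (C6=O, C7=C7a, C3a=C4). Its only sp3 atom, C5, carries a methoxy and an allyl group, so ring B is a blocked ortho-quinol ether, and O1–C7a=C7–C6=O is a vinylogous ester. C2 (S) and C3 (S) are adjacent, with aryl and methyl trans; C5 (S) has its methoxy group on the face of the C2 aryl group and its allyl group on the face of the C3 methyl group, and it is separated from C3 by the sp2 atoms C3a and C4 of a nearly flat ring, so C2/C3 cannot be expected to steer it. The molecule is fragile in three ways: heat opens a Cope shift of the C5 allyl group to C3a and a retro-Claisen shift to O6, from where a Claisen shift to C7 ends in an arene; acid invites dienone–phenol migration, loss of methanol and opening of the benzylic C2–O1 bond; and the diene can dimerise by Diels–Alder reaction. The real difficulty is therefore C5, a fully substituted O- and C-bearing stereocenter next to a ketone in a ring that tends to aromatise, which must be made at low temperature, at one of four competing sites (O6, C5, C7, C3a), with face control from outside the molecule. The key step exploits the fact that C5 carries geminally, next to C6=O, exactly the two halves of allyl methyl ether (CH3O and CH2CH=CH2), so C5 can be read as a divalent carbon inserted into the O–allyl bond, and ring B without these groups is the flat, stable 5-diazo-6-oxo (ortho-quinone diazide) system. In addition, O1 is conjugated with C6=O but not with C5, which makes the two carbonyl groups of the 5,6-dione different and allows nitrogen to be placed on C5 alone.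

## Logic of the disconnections

**12 ⇒ 8 + 9.**
- Bonds cut: both exocyclic bonds of C5 at once, C5–O(methoxy) and C5–CH2(allyl).
- Reason: the two substituents together are 9, and C5 lies alpha to C6=O, where a diazo carbon is stable. In one sentence, the route is the insertion of the divalent C5 of 8 into the O–allyl bond of 9 by ylide formation and [2,3] shift.
- Gain: the quaternary stereocenter, both of its substituents and the dearomatised state of ring B disappear together. What remains is a flat ring B with only the C2/C3 pair.
- Demand: carbene transfer must go to oxygen and not to the alkene. The shift must go to C5 at or below room temperature, and the face of C5 must be chosen by the catalyst.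

**8 ⇒ 6.**
- Bond cut: C5=N2, replaced by C5=O.
- Reason: in 6 the C6 carbonyl is deactivated by O1 through C7a=C7, and the C5 carbonyl is not. Nitrogen can therefore be brought in by condensation, without nitration or azo chemistry on a molecule that has a second electron-rich arene.
- Gain: one operation from a dione.
- Demand: attack at C5 only, short handling, and no strong base, because the C3–H of 6 allows tautomerisation toward an aromatic benzofuran.

**6 ⇒ 5.**
- Bonds changed: C6=O back to C6–OCH3, and C5=O back to C5–OH.
- Reason: 5 is exactly what the ring A forming step delivers.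
- Gain: no protecting groups and no separate demethylation.
- Demand: oxygen must be delivered ortho (to C6). Delivery para to C7a would break ring A.

**5 ⇒ 3 + 4.**
- Bonds cut: C3–C3a and O1–C2, that is, ring A.
- Reason: both bonds flank the two adjacent stereocenters, so C2 and C3 are set together.
- Gain: two flat, achiral pieces.
- Demand: regiocontrol by chelation of 4, enantioface selection at the first C–C bond, and trans ring closure.

**3 ⇒ 1 + 2.**
- Bond cut: the aryl–C(sp2) bond.
- Reason: it guarantees the E alkene that the trans closure relies on.
- Gain: two commercial compounds.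
- Demand: retention of alkene geometry.

## Other disconnections considered

**Alternative 1:** (the first that comes to mind) cut C5–OCH3 only.
- Forward key step: oxidative dearomatisation of the allyl phenol A1 with PhI(OAc)2 in methanol.
- Site selectivity: the phenoxenium-type intermediate carries charge at C5, C7 and C3a. C3a is para to O6 and alkyl-substituted, and attack there leads to the cross-conjugated dienone pattern that is generally preferred. Methanol is therefore expected to add at C3a rather than at C5.
- Face control: the external nucleophile is not bound to any chiral element, so the faces of C5 stay uncontrolled.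
- Step economy: A1 itself needs an allylation/Claisen sequence on top of the ring A synthesis.

**Alternative 2:** cut C5–allyl by a [3,3] shift back to C3a.
- Forward key steps: acid-promoted formal [3+2] cycloaddition of the quinone monoketal A2 with 3 to give the 3a-allyl dienone A3, then a suprafacial thermal Cope shift that relays the C3a configuration to C5.
- The stereochemical relay is attractive, but A3 must carry allyl cis to the adjacent C3 methyl group, which is the more crowded arrangement.
- The cationic cycloaddition competes with a [5+2] mode and has no established enantioselective version.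
- The cross-conjugated A3 is not expected to be less stable than the linear dienone, so there is little driving force.
- At the temperature of the Cope shift, the retro-Claisen shift to O6 and the onward Claisen shift to C7 with aromatisation are also open. The target would be a way station and not the sink.

**Alternative 3:** cut C5–allyl with allyl as the electrophile.
- Forward key step: asymmetric dearomative allylation of the phenol A4 with a zerovalent palladium catalyst (Tsuji–Trost type), or the thermal ortho-Claisen shift of its allyl ether A5.
- The phenolate is ambident (O6, C7, C5, C3a), and C5 is the hindered, already substituted site.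
- Attack at C7 is followed by irreversible tautomerisation to an arene, so any reversibility funnels material away from C5.
- The chosen plan removes this competition, because its reactive carbon is C5 by construction.

Key step: step 5

Assumption: the (4R,5R) ligand in step 2 is written for the (2S,3S) product; the sense of induction cannot be derived with certainty, and the equally available mirror-image ligand would be used if it is opposite. Step 5 is written for whichever of the two equally available enantiomers of the dirhodium catalyst gives the (5S) product.

## Steps

Step 1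
Reactants: 1 5-bromo-1,2,3-trimethoxybenzene; 2 (E)-prop-1-en-1-ylboronic acid
Product: 3 (E)-1,2,3-trimethoxy-5-(prop-1-en-1-yl)benzene ((E)-isoelemicin)
Conditions: Pd(PPh3)4 (3 mol %), K2CO3 (2 equiv), 1,4-dioxane/H2O, 85 °C
Reagents that add atoms: none
Why: Suzuki–Miyaura coupling; transmetalation and reductive elimination proceed with retention, so the E geometry of 2 is carried into 3, and no sensitive group is present.

Step 2
Reactants: 3 (E)-isoelemicin; 4 2-methoxy-1,4-benzoquinone
Product: 5 (2S,3S)-6-methoxy-3-methyl-2-(3,4,5-trimethoxyphenyl)-2,3-dihydro-1-benzofuran-5-ol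
Conditions: TiCl2(OiPr)2 (1.2 equiv), (4R,5R)-TADDOL (1.3 equiv), 4 Å MS, CH2Cl2, −78 → 0 °C; then H2O
Reagents that add atoms: none
Why: Lewis-acid-promoted formal [3+2] cycloaddition of a 2-alkoxy-1,4-benzoquinone with an (E)-propenylarene, a reaction known with TADDOLates of tetravalent titanium for exactly this product class. Chelation of the methoxy group and the adjacent carbonyl of 4 directs the methyl-bearing alkene carbon to the quinone CH that becomes C3a, the benzylic cation is trapped by the neighbouring carbonyl oxygen (O1–C2), and tautomerisation gives the phenol. C3 is set by the shielded quinone face in the chiral chelate and C2 by closure anti to the methyl group (trans); recrystallisation of 5 should raise the enantiopurity.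

Step 3
Reactants: 5 (2S,3S)-6-methoxy-3-methyl-2-(3,4,5-trimethoxyphenyl)-2,3-dihydro-1-benzofuran-5-ol
Product: 6 (2S,3S)-3-methyl-2-(3,4,5-trimethoxyphenyl)-2,3-dihydro-1-benzofuran-5,6-dione
Conditions: IBX (1.1 equiv), DMF, 0 → 23 °C, dark
Reagents that add atoms: 2-iodoxybenzoic acid (IBX), O=C1OI(=O)(O)c2ccccc12
Why: Oxidative demethylation of a 2-methoxyphenol with IBX; the phenol binds to pentavalent iodine and oxygen is passed within the complex to the ortho carbon C6, whose positive character is stabilised by its methoxy group, and the hemiketal collapses with loss of methanol. The inner-sphere delivery avoids attack at the para carbon C7a, which would open ring A; C2 and C3 are untouched.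

Step 4
Reactants: 6 (2S,3S)-3-methyl-2-(3,4,5-trimethoxyphenyl)-2,3-dihydro-1-benzofuran-5,6-dione
Product: 8 (2S,3S)-5-diazo-3-methyl-2-(3,4,5-trimethoxyphenyl)-3,5-dihydro-1-benzofuran-6(2H)-one, via C5 tosylhydrazone 7 (not isolated)
Conditions: TsNHNH2 (1.0 equiv), CH2Cl2/MeOH, −10 → 20 °C, dark; then basic Al2O3, CH2Cl2
Reagents that add atoms: p-toluenesulfonyl hydrazide, Cc1ccc(cc1)S(=O)(=O)NN
Why: Monocondensation of a 1,2-dione with tosylhydrazide and base-induced loss of sulfinate (Bamford–Stevens-type diazo formation), the standard way from 1,2-diones and ortho-quinones to alpha-diazoketones and quinone diazides. C5=O reacts because C6=O is the carbonyl of the vinylogous ester O1–C7a=C7–C6=O, and the donor-substituted quinone is a weak oxidant toward the hydrazide.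

Step 5
Reactants: 8 (2S,3S)-5-diazo-3-methyl-2-(3,4,5-trimethoxyphenyl)-3,5-dihydro-1-benzofuran-6(2H)-one; 9 allyl methyl ether
Product: 12 (2S,3S,5S)-5-methoxy-3-methyl-5-(prop-2-en-1-yl)-2-(3,4,5-trimethoxyphenyl)-3,5-dihydro-1-benzofuran-6(2H)-one (target), via rhodium quinoid carbene 10 (not isolated), via allyl methyl oxonium ylide 11 (not isolated)
Conditions: Rh2(TCPTTL)4 (1 mol %, as the single enantiomer that gives 5S; TCPTTL = N-tetrachlorophthaloyl-tert-leucinate), 9 (20 equiv), CH2Cl2, 4 Å MS, slow addition of 8, 0 → 25 °C, dark
Reagents that add atoms: none
Why: Proposed new method: Rh2(TCPTTL)4 takes N2 out of 8 to give the electrophilic quinoid carbene 10, the ether oxygen of 9 adds to the empty p orbital at C5 to give the oxonium ylide 11, and a [2,3]-sigmatropic shift through a five-membered envelope transition state breaks the O–CH2 bond while the allyl terminus bonds to C5, so that the C5–OMe and C5–allyl bonds are made and ring B is dearomatised in one operation. The closest known reaction types are the rhodium-catalysed intermolecular oxonium ylide formation/[2,3] shift of allyl methyl ethers with alpha-diazocarbonyl compounds, the Doyle–Kirmse reaction of allyl sulfides, and the capture of quinoid carbenes by ethers as oxonium ylides; what is new is that the ylide carbon is the ortho carbon of a phenoxide, so the shift costs the aromatic sextet. This cost should be covered, because 11 is an aryl dialkyl oxonium zwitterion lying far above the neutral dienone, and because dearomatising sigmatropic shifts of much less energetic precursors (the first stage of the aromatic Claisen and Sommelet–Hauser rearrangements) are routine. No ring is closed; rings A and C are spectators. The one new stereocenter, C5, is under catalyst control: the flat carbene lies in the chiral pocket of the four ligands with its C6=O edge and its C4–H edge differentiated, 9 has to add to the open face (required: the face of the C2 aryl group), and the allyl terminus then replaces rhodium on the opposite face (the face of the C3 methyl group), which gives 5S, while C2 and C3 point out of the pocket and should perturb this little. Site selectivity is secured by the substrate, since the divalent carbon is C5 by construction and O6, C7 and C3a, which compete in every allyl-cation or thermal approach, are not addressed, and a [1,2] shift would give the same constitution because the allyl group is unsubstituted. The chemoselectivity needed is attack at oxygen over cyclopropanation, which is favoured by the electron-poor carbene and ligand set, by the unhindered methoxy oxygen, by the monosubstituted and inductively deactivated alkene of 9 and by its large excess, while slow addition of 8 suppresses azine formation. At or below 25 °C and without acid or base, the Cope (to C3a) and retro-Claisen (to O6) channels of 12 stay closed.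

## Compound list

1 | 5-bromo-1,2,3-trimethoxybenzene | COc1cc(Br)cc(OC)c1OC | starting material
2 | (E)-prop-1-en-1-ylboronic acid | C/C=C/B(O)O | starting material
3 | (E)-1,2,3-trimethoxy-5-(prop-1-en-1-yl)benzene | C/C=C/c1cc(OC)c(OC)c(OC)c1 | intermediate
4 | 2-methoxy-1,4-benzoquinone | COC1=CC(=O)C=CC1=O | starting material
5 | (2S,3S)-6-methoxy-3-methyl-2-(3,4,5-trimethoxyphenyl)-2,3-dihydro-1-benzofuran-5-ol | Oc1cc2c(cc1OC)O[C@H](c1cc(OC)c(OC)c(OC)c1)[C@H]2C | intermediate
6 | (2S,3S)-3-methyl-2-(3,4,5-trimethoxyphenyl)-2,3-dihydro-1-benzofuran-5,6-dione | O=C1C=C2C(=CC1=O)O[C@H](c1cc(OC)c(OC)c(OC)c1)[C@H]2C | intermediate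
7 | C5 mono(tosylhydrazone) of 6 (C=N geometry open) | Cc1ccc(cc1)S(=O)(=O)NN=C1C=C2C(=CC1=O)O[C@H](c1cc(OC)c(OC)c(OC)c1)[C@H]2C | intermediate
8 | (2S,3S)-5-diazo-3-methyl-2-(3,4,5-trimethoxyphenyl)-3,5-dihydro-1-benzofuran-6(2H)-one | [N-]=[N+]=C1C=C2C(=CC1=O)O[C@H](c1cc(OC)c(OC)c(OC)c1)[C@H]2C | intermediate
9 | allyl methyl ether (3-methoxyprop-1-ene) | C=CCOC | starting material
10 | C5 rhodium quinoid carbene from 8 (the Rh2(TCPTTL)4 unit is drawn as [Rh]) | [Rh]=C1C=C2C(=CC1=O)O[C@H](c1cc(OC)c(OC)c(OC)c1)[C@H]2C | intermediate
11 | (2S,3S)-5-[allyl(methyl)oxonio]-3-methyl-2-(3,4,5-trimethoxyphenyl)-2,3-dihydro-1-benzofuran-6-olate | C=CC[O+](C)c1cc2c(cc1[O-])O[C@H](c1cc(OC)c(OC)c(OC)c1)[C@H]2C | intermediate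
12 | (2S,3S,5S)-5-methoxy-3-methyl-5-(prop-2-en-1-yl)-2-(3,4,5-trimethoxyphenyl)-3,5-dihydro-1-benzofuran-6(2H)-one | C=CC[C@]1(OC)C=C2C(=CC1=O)O[C@H](c1cc(OC)c(OC)c(OC)c1)[C@H]2C | target

## Step count and least certain steps

Total step count: 5. Longest linear sequence: 5 (1 → 3 → 5 → 6 → 8 → 12).

**Step 5 (key step, bears the label "Proposed new method:").**
- The most likely failure is poor facial selectivity at C5. Release of rhodium from the ylide restores the aromatic sextet, so the shift may start from the metal-free planar ylide, where only the remote C2/C3 pair tells the faces apart.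
- Further risks are carbene transfer to the C=C bond of 9 instead of its oxygen, transfer of allyl or methyl to the phenoxide oxygen with rearomatisation, and sluggish loss of N2 from the stabilised diazo group, which would call for heat and so open the [3,3] channels. The two C5 epimers would be diastereomers and should be separable.
- Fallback (known chemistry), from 6 back to 12: the polarity at C5 is inverted and the two bonds are made one after the other. Catalytic asymmetric allylboration of the more electrophilic C5 carbonyl of 6 (allylB(pin), 3,3'-dibromo-BINOL of the appropriate handedness for 5S, t-BuOH, toluene, −20 °C) is a reaction type established for ketones and for isatins, whose ketone next to a deactivated carbonyl resembles 6. It should give the ortho-quinol (2S,3S,5S)-5-hydroxy-3-methyl-5-(prop-2-en-1-yl)-2-(3,4,5-trimethoxyphenyl)-3,5-dihydro-1-benzofuran-6(2H)-one F1. O-methylation without a free alkoxide (MeOTf, 2,6-di-tert-butyl-4-methylpyridine, CH2Cl2, 0 °C) then returns to 12; these conditions are chosen because the alkoxide would undergo an anionic oxy-Cope shift to C3a.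

**Step 2.**
- The most likely failures are incomplete enantioface discrimination and diversion into the [2+2] and [5+2] closure modes. The reaction is stepwise through a long-lived benzylic cation, and the chiral titanium species may be a mixture of aggregates.
- Fallback, from 3 and 4 back to 5: the same cycloaddition with achiral TiCl2(OiPr)2 gives the racemic trans phenol rac-(2S*,3S*)-6-methoxy-3-methyl-2-(3,4,5-trimethoxyphenyl)-2,3-dihydro-1-benzofuran-5-ol F2. Acylation with (1S,4R)-camphanoyl chloride (Et3N, DMAP, CH2Cl2) and separation of the diastereomeric esters by crystallisation or chromatography gives the (2S,3S)-configured (1S,4R)-camphanate of 5 F3. LiOH in THF/H2O followed by acidification then frees 5.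

**Step 3.**
- The most likely failures are oxygen transfer to the free ortho position C4, outer-sphere oxidation with attack at C7a and opening of ring A (5 is a hydroquinone monoether), and tautomerisation of the quinone through C3–H on prolonged handling.
- Fallback, from 5 back to 6: the redox step and the demethylation are separated. Chelation-assisted cleavage of the methyl ether next to the free phenol (AlCl3, pyridine, CH2Cl2, reflux) gives the catechol (2S,3S)-3-methyl-2-(3,4,5-trimethoxyphenyl)-2,3-dihydro-1-benzofuran-5,6-diol F4. Mild dehydrogenation (Ag2O, Na2SO4, Et2O, 0 °C) then gives 6.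

**Step 4.**
- The most likely failures are reduction of the quinone by the hydrazide, conjugate addition instead of condensation, and base-induced tautomerisation during loss of sulfinate.
- Fallback, from 6 back to 8: the classical nitrosophenol route. NH2OH·HCl in EtOH at 0 °C gives the monooxime (2S,3S)-5-(hydroxyimino)-3-methyl-2-(3,4,5-trimethoxyphenyl)-3,5-dihydro-1-benzofuran-6(2H)-one F5. Na2S2O4 in THF/H2O gives the aminophenol (2S,3S)-5-amino-3-methyl-2-(3,4,5-trimethoxyphenyl)-2,3-dihydro-1-benzofuran-6-ol F6. Diazotisation (NaNO2, dilute HCl/THF, 0 °C, then NaHCO3) then gives 8.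

## Further compounds

F1 | step 5 | (2S,3S,5S)-5-hydroxy-3-methyl-5-(prop-2-en-1-yl)-2-(3,4,5-trimethoxyphenyl)-3,5-dihydro-1-benzofuran-6(2H)-one | C=CC[C@]1(O)C=C2C(=CC1=O)O[C@H](c1cc(OC)c(OC)c(OC)c1)[C@H]2C
F2 | step 2 | rac-(2S*,3S*)-6-methoxy-3-methyl-2-(3,4,5-trimethoxyphenyl)-2,3-dihydro-1-benzofuran-5-ol (both enantiomers) | Oc1cc2c(cc1OC)O[C@H](c1cc(OC)c(OC)c(OC)c1)[C@H]2C.Oc1cc2c(cc1OC)O[C@@H](c1cc(OC)c(OC)c(OC)c1)[C@@H]2C
F3 | step 2 | (2S,3S)-6-methoxy-3-methyl-2-(3,4,5-trimethoxyphenyl)-2,3-dihydro-1-benzofuran-5-yl (1S,4R)-camphanate | O=C(Oc1cc2c(cc1OC)O[C@H](c1cc(OC)c(OC)c(OC)c1)[C@H]2C)[C@@]12CC[C@@](C)(C(=O)O1)C2(C)C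
F4 | step 3 | (2S,3S)-3-methyl-2-(3,4,5-trimethoxyphenyl)-2,3-dihydro-1-benzofuran-5,6-diol | Oc1cc2c(cc1O)O[C@H](c1cc(OC)c(OC)c(OC)c1)[C@H]2C
F5 | step 4 | (2S,3S)-5-(hydroxyimino)-3-methyl-2-(3,4,5-trimethoxyphenyl)-3,5-dihydro-1-benzofuran-6(2H)-one | ON=C1C=C2C(=CC1=O)O[C@H](c1cc(OC)c(OC)c(OC)c1)[C@H]2C
F6 | step 4 | (2S,3S)-5-amino-3-methyl-2-(3,4,5-trimethoxyphenyl)-2,3-dihydro-1-benzofuran-6-ol | Nc1cc2c(cc1O)O[C@H](c1cc(OC)c(OC)c(OC)c1)[C@H]2C
A1 | alternative 1 | (2S,3S)-3-methyl-5-(prop-2-en-1-yl)-2-(3,4,5-trimethoxyphenyl)-2,3-dihydro-1-benzofuran-6-ol | C=CCc1cc2c(cc1O)O[C@H](c1cc(OC)c(OC)c(OC)c1)[C@H]2C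
A2 | alternative 2 | 4,4,5-trimethoxy-2-(prop-2-en-1-yl)cyclohexa-2,5-dien-1-one | C=CCC1=CC(OC)(OC)C(OC)=CC1=O
A3 | alternative 2 | (2S,3S,3aR)-5-methoxy-3-methyl-3a-(prop-2-en-1-yl)-2-(3,4,5-trimethoxyphenyl)-3,3a-dihydro-1-benzofuran-6(2H)-one | C=CC[C@@]12C=C(OC)C(=O)C=C1O[C@H](c1cc(OC)c(OC)c(OC)c1)[C@H]2C
A4 | alternative 3 | (2S,3S)-5-methoxy-3-methyl-2-(3,4,5-trimethoxyphenyl)-2,3-dihydro-1-benzofuran-6-ol | COc1cc2c(cc1O)O[C@H](c1cc(OC)c(OC)c(OC)c1)[C@H]2C
A5 | alternative 3 | (2S,3S)-5-methoxy-3-methyl-6-(prop-2-en-1-yloxy)-2-(3,4,5-trimethoxyphenyl)-2,3-dihydro-1-benzofuran | COc1cc2c(cc1OCC=C)O[C@H](c1cc(OC)c(OC)c(OC)c1)[C@H]2C
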